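The benzene ring is built last. O1, C2, C3, C3a and C7a, with the trans-(2R,3S) pair, come intact from 2-deoxy-D-ribose as a 4-silyloxy-5-isopropenyl-4,5-dihydrofuran whose C2 carries a methyl trimethylsilyl ketene acetal. The key step exploits the meta-dioxygenated acetyl arene (ring C3a–C4–C5–C6–C7–C7a, oxygens at C6 and C7a, acetyl at C5): one [4+2] cycloaddition of this 1,1,3-trioxygenated diene with but-3-yn-2-one forms C3a–C4 and C5–C6, and loss of methanol aromatises the ring without touching C2 or C3. O-Methylation, desilylation and esterification with (Z)-2-(acetoxymethyl)but-2-enoic acid, made from but-2-yn-1-ol, complete the synthesis.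

Key step: step 11

Remark: the enoate geometry (drawn E) and the ketene acetal geometry (drawn Z) are assumed; either isomer leads to the same dienolate and the same arene, so neither affects the outcome.

Step 1
Reactants: 1 2-deoxy-D-ribose
Product: 2 2-deoxy-D-ribono-1,4-lactone, i.e. (4S,5R)-4-hydroxy-5-(hydroxymethyl)oxolan-2-one
Conditions: Br2, H2O, rt, dark; air purge, weakly basic anion-exchange resin, evaporation
Reagents that add atoms: none
Why: Bromine-water oxidation of the free aldose at the hemiacetal carbon should give the aldonic acid, which closes to the five-membered lactone, and neither stereocentre is involved.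

Step 2
Reactants: 2 2-deoxy-D-ribono-1,4-lactone
Product: 3 (4S,5R)-4-(tert-butyldimethylsilyloxy)-5-[(tert-butyldimethylsilyloxy)methyl]oxolan-2-one
Conditions: TBSCl (2.5 equiv), imidazole, DMF, rt
Reagents that add atoms: tert-butyldimethylsilyl chloride, CC(C)(C)[Si](C)(C)Cl
Why: Imidazole-promoted silylation of both hydroxyl groups is routine and masks the future C3 oxygen as a poor leaving group.

Step 3
Reactants: 3 the bis-silylated lactone; 4 methyl acetate
Product: 6 methyl 2-[(4S,5R)-4-(tert-butyldimethylsilyloxy)-5-[(tert-butyldimethylsilyloxy)methyl]-2-hydroxyoxolan-2-yl]acetate (hemiketal, both anomers), via methyl acetate lithium enolate 5 (not isolated)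
Conditions: LiN(i-Pr)2 (2.2 equiv), 4 (2.2 equiv), THF, −78 °C; then 3, −78 °C; AcOH quench at −78 °C
Reagents that add atoms: none
Why: Claisen-type addition of the ester enolate to the lactone carbonyl at −78 °C should outrun deprotonation of the lactone α-CH2, and the adduct does not collapse before the cold acid quench.

Step 4
Reactants: 6 the hemiketal
Product: 8 methyl (2E)-2-[(4S,5R)-4-(tert-butyldimethylsilyloxy)-5-[(tert-butyldimethylsilyloxy)methyl]oxolan-2-ylidene]acetate, via hemiketal trifluoroacetate 7 (not isolated)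
Conditions: (CF3CO)2O, pyridine, CH2Cl2, 0 °C → rt
Reagents that add atoms: none
Why: Acylation of the anomeric hydroxyl and base-mediated loss of trifluoroacetate (dehydration of a ketose hemiketal to an exo-glycal) should give the conjugated push–pull enol ether, with E geometry favoured because ring C3 is unsubstituted.

Step 5
Reactants: 8 the bis-silylated enoate
Product: 9 methyl (2E)-2-[(4S,5R)-4-(tert-butyldimethylsilyloxy)-5-(hydroxymethyl)oxolan-2-ylidene]acetate
Conditions: HF·pyridine, pyridine, THF, 0 °C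
Reagents that add atoms: none
Why: Buffered HF·pyridine cleaves the primary silyl ether much faster than the hindered secondary one (selective desilylation), and the ester-conjugated enol ether tolerates the weakly acidic medium.

Step 6
Reactants: 9 the primary alcohol
Product: 10 methyl (2E)-2-[(4S,5S)-4-(tert-butyldimethylsilyloxy)-5-formyloxolan-2-ylidene]acetate
Conditions: Dess–Martin periodinane, pyridine, CH2Cl2, 0 °C → rt
Reagents that add atoms: none
Why: Dess–Martin oxidation under pyridine buffering is mild enough to give the aldehyde without epimerising C5 or expelling the β-silyloxy group.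

Step 7
Reactants: 10 the aldehyde
Product: 11 methyl (2E)-2-[(4S,5R)-4-(tert-butyldimethylsilyloxy)-5-(1-hydroxyethyl)oxolan-2-ylidene]acetate (both carbinol epimers)
Conditions: MeMgBr, THF, −78 °C; then H2O/NH4Cl
Reagents that add atoms: methylmagnesium bromide, C[Mg]Br
Why: Grignard addition to the aldehyde at −78 °C is far faster than attack on the deactivated β-alkoxy enoate; the new carbinol centre forms unselectively and is erased in step 8.

Step 8
Reactants: 11 the secondary alcohol
Product: 12 methyl (2E)-2-[(4S,5S)-5-acetyl-4-(tert-butyldimethylsilyloxy)oxolan-2-ylidene]acetate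
Conditions: Dess–Martin periodinane, pyridine, CH2Cl2, rt
Reagents that add atoms: none
Why: Dess–Martin oxidation of the secondary alcohol should give the methyl ketone and remove the carbinol stereocentre.

Step 9
Reactants: 12 the methyl ketone
Product: 13 methyl (2E)-2-[(4S,5R)-4-(tert-butyldimethylsilyloxy)-5-(prop-1-en-2-yl)oxolan-2-ylidene]acetate
Conditions: Ph3PCH3Br, KOtBu, THF, 0 °C; then 12, −78 → 0 °C
Reagents that add atoms: methyltriphenylphosphonium bromide, C[P+](c1ccccc1)(c1ccccc1)c1ccccc1.[Br-]
Why: Wittig methylenation of the ketone installs the isopropenyl group while the ester is inert to the ylide; the trans C4/C5 arrangement is the more stable one, so C5 should keep its configuration.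

Step 10
Reactants: 13 the isopropenyl enoate
Product: 15 (4S,5R)-4-(tert-butyldimethylsilyloxy)-2-[(Z)-2-methoxy-2-(trimethylsilyloxy)ethenyl]-5-(prop-1-en-2-yl)-4,5-dihydrofuran, via lithium dienolate 14 (not isolated)
Conditions: LiN(i-Pr)2 (1.2 equiv), Me3SiCl (1.5 equiv, present before the base), THF, −78 °C; solvent exchange to pentane, filtration under argon; used crude at once
Reagents that add atoms: chlorotrimethylsilane, C[Si](C)(C)Cl
Why: The ester carbonyl directs the amide base to the syn γ-CH2 (ring C3), and the vinylogous enolate is O-silylated immediately by the chlorosilane already present (ketene acetal diene formation from a β-alkoxy enoate), which should leave it too short-lived at −78 °C to expel the C4 silyloxy group.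

Step 11
Reactants: 15 the ketene acetal diene; 16 but-3-yn-2-one
Product: 19 1-[(2R,3S)-3-(tert-butyldimethylsilyloxy)-6-hydroxy-2-(prop-1-en-2-yl)-2,3-dihydro-1-benzofuran-5-yl]ethanone, via cyclohexadiene cycloadduct 17 (not isolated), via aryl trimethylsilyl ether 18 (not isolated)
Conditions: 16 (1.5 equiv), toluene, −40 °C → rt; then 0.1 M aq. citric acid, THF, 0 °C
Reagents that add atoms: none
Why: The diene C3=C2–CH=C(OMe)OSiMe3 should add to the ynone either as an asynchronous Diels–Alder reaction or by vinylogous Mukaiyama–Michael addition followed by six-membered closure, forming C3a–C4 and C5–C6. The closest known reaction type is the benzannulation of 1-alkoxy-1-silyloxy-3-oxy dienes with alkynones, which gives 2-hydroxy-4-alkoxy acyl arenes. The carbocycle closes by intermolecular [4+2] cycloaddition (in the stepwise limit a 6-exo-trig attack of the allenolate carbon C5 on the silyloxycarbenium carbon C6), and adduct 17, with a mixed ketal at C6 and a hydrogen at C3a, aromatises by 1,4-loss of methanol before dilute acid removes the aryl silyl group. No stereocentre is created, and C2 and C3, fixed by the sugar, take no part. The regiochemistry needed (C3a to the unsubstituted alkyne carbon, C6 to the acetyl-bearing carbon) is secured because all three oxygen donors concentrate nucleophilicity at C3a while the ynone is electrophilic at its terminal carbon. Survival of the C3 silyloxy group relies on the absence of Lewis and strong acids, the low temperature and the poor leaving-group ability of silyloxide, and any material that lost silanol in place of methanol would simply be 20.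

Step 12
Reactants: 19 the chelated phenol
Product: 20 1-[(2R,3S)-3-(tert-butyldimethylsilyloxy)-6-methoxy-2-(prop-1-en-2-yl)-2,3-dihydro-1-benzofuran-5-yl]ethanone
Conditions: MeI, K2CO3, DMF, 40 °C
Reagents that add atoms: iodomethane, CI
Why: Williamson O-methylation of the phenoxide; gentle warming in DMF overcomes the hydrogen bond to the acetyl group, and the silyl ether and the stereocentres are inert to carbonate.

Step 13
Reactants: 20 the methyl ether
Product: 21 1-[(2R,3S)-3-hydroxy-6-methoxy-2-(prop-1-en-2-yl)-2,3-dihydro-1-benzofuran-5-yl]ethanone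
Conditions: TBAF, AcOH (1:1), THF, 0 °C → rt
Reagents that add atoms: none
Why: Fluoride-mediated desilylation of the secondary benzylic ether, buffered with acetic acid so that the 3-hydroxy-2,3-dihydrobenzofuran neither eliminates to the benzofuran nor epimerises.

Step 14
Reactants: 22 but-2-yn-1-ol
Product: 23 (Z)-2-(tributylstannyl)but-2-en-1-ol
Conditions: Bu3SnH, [Cp*RuCl]4 (cat.), CH2Cl2, rt
Reagents that add atoms: tributyltin hydride, CCCC[SnH](CCCC)CCCC
Why: Ruthenium-catalysed trans-hydrostannation of a propargylic alcohol places tin on the alkyne carbon next to the hydroxyl group by anti addition, which sets methyl and tin cis and so fixes the Z geometry of the acid.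

Step 15
Reactants: 23 the alkenylstannane
Product: 24 (Z)-2-iodobut-2-en-1-ol
Conditions: I2, CH2Cl2, 0 °C
Reagents that add atoms: iodine, II
Why: Iododestannylation of an alkenylstannane proceeds with retention of alkene geometry.

Step 16
Reactants: 24 the alkenyl iodide
Product: 26 (Z)-2-(hydroxymethyl)but-2-enoic acid (sarracinic acid), via dilithio alkenyl alkoxide 25 (not isolated)
Conditions: t-BuLi (3.1 equiv), Et2O, −78 °C; CO2 (gas), −78 °C → rt; 1 M HCl
Reagents that add atoms: carbon dioxide, O=C=O
Why: The first equivalent of tert-butyllithium forms the alkoxide, iodine–lithium exchange then gives a configurationally stable alkenyllithium, and its carboxylation retains the geometry, so CO2H ends up cis to methyl.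

Step 17
Reactants: 26 sarracinic acid
Product: 27 (Z)-2-(acetoxymethyl)but-2-enoic acid
Conditions: Ac2O, pyridine, CH2Cl2, 0 °C → rt; aqueous work-up
Reagents that add atoms: acetic anhydride, CC(=O)OC(C)=O
Why: Acetylation of the primary allylic alcohol with acetic anhydride and pyridine; the carboxyl group is recovered as the free acid after the aqueous work-up.

Step 18
Reactants: 21 the C3 alcohol; 27 the acetoxy acid
Product: 29 (2R,3S)-5-acetyl-6-methoxy-2-(prop-1-en-2-yl)-2,3-dihydro-1-benzofuran-3-yl (Z)-2-(acetoxymethyl)but-2-enoate (CNP0221694.1), via mixed anhydride 28 (not isolated)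
Conditions: 27, 2,4,6-trichlorobenzoyl chloride, Et3N, toluene, rt; then 21, DMAP (cat.), toluene, rt
Reagents that add atoms: none
Why: Yamaguchi esterification: the hindered mixed anhydride should transfer only the butenoyl group to the secondary alcohol with retention at C3 (the C3–O bond is not broken), and a short reaction at room temperature with little DMAP limits Z-to-E isomerisation.

Compound list
1 | 2-deoxy-D-ribose | O=CC[C@H](O)[C@H](O)CO | starting material
2 | 2-deoxy-D-ribono-1,4-lactone, (4S,5R)-4-hydroxy-5-(hydroxymethyl)oxolan-2-one | O=C1C[C@H](O)[C@@H](CO)O1 | intermediate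
3 | (4S,5R)-4-(tert-butyldimethylsilyloxy)-5-[(tert-butyldimethylsilyloxy)methyl]oxolan-2-one | O=C1C[C@H](O[Si](C)(C)C(C)(C)C)[C@@H](CO[Si](C)(C)C(C)(C)C)O1 | intermediate
4 | methyl acetate | COC(C)=O | starting material
5 | lithium enolate of methyl acetate | [Li+].[O-]C(=C)OC | intermediate (not isolated)
6 | methyl 2-[(4S,5R)-4-(tert-butyldimethylsilyloxy)-5-[(tert-butyldimethylsilyloxy)methyl]-2-hydroxyoxolan-2-yl]acetate | COC(=O)CC1(O)C[C@H](O[Si](C)(C)C(C)(C)C)[C@@H](CO[Si](C)(C)C(C)(C)C)O1 | intermediate
7 | methyl 2-[(4S,5R)-4-(tert-butyldimethylsilyloxy)-5-[(tert-butyldimethylsilyloxy)methyl]-2-(trifluoroacetoxy)oxolan-2-yl]acetate | COC(=O)CC1(OC(=O)C(F)(F)F)C[C@H](O[Si](C)(C)C(C)(C)C)[C@@H](CO[Si](C)(C)C(C)(C)C)O1 | intermediate (not isolated)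
8 | methyl (2E)-2-[(4S,5R)-4-(tert-butyldimethylsilyloxy)-5-[(tert-butyldimethylsilyloxy)methyl]oxolan-2-ylidene]acetate | COC(=O)/C=C1\C[C@H](O[Si](C)(C)C(C)(C)C)[C@@H](CO[Si](C)(C)C(C)(C)C)O1 | intermediate
9 | methyl (2E)-2-[(4S,5R)-4-(tert-butyldimethylsilyloxy)-5-(hydroxymethyl)oxolan-2-ylidene]acetate | COC(=O)/C=C1\C[C@H](O[Si](C)(C)C(C)(C)C)[C@@H](CO)O1 | intermediate
10 | methyl (2E)-2-[(4S,5S)-4-(tert-butyldimethylsilyloxy)-5-formyloxolan-2-ylidene]acetate | COC(=O)/C=C1\C[C@H](O[Si](C)(C)C(C)(C)C)[C@@H](C=O)O1 | intermediate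
11 | methyl (2E)-2-[(4S,5R)-4-(tert-butyldimethylsilyloxy)-5-(1-hydroxyethyl)oxolan-2-ylidene]acetate (carbinol epimers) | COC(=O)/C=C1\C[C@H](O[Si](C)(C)C(C)(C)C)[C@@H](C(C)O)O1 | intermediate
12 | methyl (2E)-2-[(4S,5S)-5-acetyl-4-(tert-butyldimethylsilyloxy)oxolan-2-ylidene]acetate | COC(=O)/C=C1\C[C@H](O[Si](C)(C)C(C)(C)C)[C@@H](C(C)=O)O1 | intermediate
13 | methyl (2E)-2-[(4S,5R)-4-(tert-butyldimethylsilyloxy)-5-(prop-1-en-2-yl)oxolan-2-ylidene]acetate | COC(=O)/C=C1\C[C@H](O[Si](C)(C)C(C)(C)C)[C@@H](C(C)=C)O1 | intermediate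
14 | lithium dienolate of 13 | C=C(C)[C@H]1OC(\C=C(\OC)[O-])=C[C@@H]1O[Si](C)(C)C(C)(C)C.[Li+] | intermediate (not isolated)
15 | (4S,5R)-4-(tert-butyldimethylsilyloxy)-2-[(Z)-2-methoxy-2-(trimethylsilyloxy)ethenyl]-5-(prop-1-en-2-yl)-4,5-dihydrofuran | C=C(C)[C@H]1OC(\C=C(\OC)O[Si](C)(C)C)=C[C@@H]1O[Si](C)(C)C(C)(C)C | intermediate
16 | but-3-yn-2-one | C#CC(C)=O | starting material
17 | 1-[(2R,3S)-3-(tert-butyldimethylsilyloxy)-6-methoxy-2-(prop-1-en-2-yl)-6-(trimethylsilyloxy)-2,3,3a,6-tetrahydro-1-benzofuran-5-yl]ethanone | C=C(C)[C@H]1OC2=CC(OC)(O[Si](C)(C)C)C(C(C)=O)=CC2[C@@H]1O[Si](C)(C)C(C)(C)C | intermediate (not isolated)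
18 | 1-[(2R,3S)-3-(tert-butyldimethylsilyloxy)-2-(prop-1-en-2-yl)-6-(trimethylsilyloxy)-2,3-dihydro-1-benzofuran-5-yl]ethanone | C=C(C)[C@H]1Oc2cc(O[Si](C)(C)C)c(C(C)=O)cc2[C@@H]1O[Si](C)(C)C(C)(C)C | intermediate (not isolated)
19 | 1-[(2R,3S)-3-(tert-butyldimethylsilyloxy)-6-hydroxy-2-(prop-1-en-2-yl)-2,3-dihydro-1-benzofuran-5-yl]ethanone | C=C(C)[C@H]1Oc2cc(O)c(C(C)=O)cc2[C@@H]1O[Si](C)(C)C(C)(C)C | intermediate
20 | 1-[(2R,3S)-3-(tert-butyldimethylsilyloxy)-6-methoxy-2-(prop-1-en-2-yl)-2,3-dihydro-1-benzofuran-5-yl]ethanone | C=C(C)[C@H]1Oc2cc(OC)c(C(C)=O)cc2[C@@H]1O[Si](C)(C)C(C)(C)C | intermediate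
21 | 1-[(2R,3S)-3-hydroxy-6-methoxy-2-(prop-1-en-2-yl)-2,3-dihydro-1-benzofuran-5-yl]ethanone | C=C(C)[C@H]1Oc2cc(OC)c(C(C)=O)cc2[C@@H]1O | intermediate
22 | but-2-yn-1-ol | CC#CCO | starting material
23 | (Z)-2-(tributylstannyl)but-2-en-1-ol | C/C=C(/CO)[Sn](CCCC)(CCCC)CCCC | intermediate
24 | (Z)-2-iodobut-2-en-1-ol | C/C=C(/CO)I | intermediate
25 | dilithio species of 24 (lithium (E)-2-lithiobut-2-en-1-olate) | C/C=C(/C[O-])[Li].[Li+] | intermediate (not isolated)
26 | (Z)-2-(hydroxymethyl)but-2-enoic acid | C/C=C(/CO)C(=O)O | intermediate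
27 | (Z)-2-(acetoxymethyl)but-2-enoic acid | C/C=C(/COC(C)=O)C(=O)O | intermediate
28 | (Z)-2-(acetoxymethyl)but-2-enoic 2,4,6-trichlorobenzoic anhydride | C/C=C(/COC(C)=O)C(=O)OC(=O)c1c(Cl)cc(Cl)cc1Cl | intermediate (not isolated)
29 | (2R,3S)-5-acetyl-6-methoxy-2-(prop-1-en-2-yl)-2,3-dihydro-1-benzofuran-3-yl (Z)-2-(acetoxymethyl)but-2-enoate | C=C(C)[C@H]1Oc2cc(OC)c(C(C)=O)cc2[C@@H]1OC(=O)/C(=C\C)COC(C)=O | target

Total step count: 18. Longest linear sequence: 14 steps (steps 1–13 and step 18); the acid 27 is made in a four-step side branch (steps 14–17).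

Steps most likely to fail

Step 11. The ynone may oligomerise under traces of base, cycloaddition at the substituted diene terminus may be slow, or the allylic C–O bond next to the reacting terminus may ionise before the ring has aromatised. The fallback sets out from 13 and comes back at 19, replacing the silyl diene and the alkyne by an anionic Michael–Dieckmann annulation. The lithium dienolate 14, made from 13 with LiN(i-Pr)2 in THF at −78 °C, would be treated with commercial (E)-4-methoxybut-3-en-2-one. Addition through the γ-carbon (ring C3) and Claisen-type closure of the resulting ketone enolate onto the methyl ester should give 1-[(2R,3S)-3-(tert-butyldimethylsilyloxy)-4-methoxy-6-oxo-2-(prop-1-en-2-yl)-2,3,3a,4,5,6-hexahydro-1-benzofuran-5-yl]ethanone F1. On mild acidic work-up F1 loses methanol and tautomerises to phenol 19.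

Step 10. The dienolate may expel the C4 silyloxide, or the very electron-rich diene may ionise at C4 under traces of acid; either path ends in an aromatic furan. The fallback sets out from 13 and comes back at 21, and removes the leaving group before the anion is made. Desilylation of 13 (HF·pyridine, THF) gives methyl (2E)-2-[(4S,5R)-4-hydroxy-5-(prop-1-en-2-yl)oxolan-2-ylidene]acetate F2. Two equivalents of LiN(i-Pr)2 at −78 °C then form the alkoxide-dienolate, in which the C4 oxygen is an oxide and cannot leave. Trapping with Me3SiCl gives (4S,5R)-2-[(Z)-2-methoxy-2-(trimethylsilyloxy)ethenyl]-5-(prop-1-en-2-yl)-4-(trimethylsilyloxy)-4,5-dihydrofuran F3. Cycloaddition of F3 with 16 and the same dilute-acid work-up should give 1-[(2R,3S)-3,6-dihydroxy-2-(prop-1-en-2-yl)-2,3-dihydro-1-benzofuran-5-yl]ethanone F4. Phenol-selective methylation of F4 (MeI, K2CO3, DMF) gives 21.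

Step 18. The activated acyl group may isomerise from Z to E, and DMAP may displace the allylic acetate in an SN2′ sense, scrambling the side chain. The fallback sets out from 26 and comes back at 29, introducing the acetate only after the ester bond exists, so that no activated acyl species carries an allylic leaving group. Silylation of 26 (TBSCl, imidazole) gives tert-butyldimethylsilyl (Z)-2-[(tert-butyldimethylsilyloxy)methyl]but-2-enoate F5. Selective cleavage of the silyl ester (K2CO3, aqueous MeOH) gives (Z)-2-[(tert-butyldimethylsilyloxy)methyl]but-2-enoic acid F6. Yamaguchi coupling of F6 with 21 gives (2R,3S)-5-acetyl-6-methoxy-2-(prop-1-en-2-yl)-2,3-dihydro-1-benzofuran-3-yl (Z)-2-[(tert-butyldimethylsilyloxy)methyl]but-2-enoate F7. HF·pyridine then gives (2R,3S)-5-acetyl-6-methoxy-2-(prop-1-en-2-yl)-2,3-dihydro-1-benzofuran-3-yl (Z)-2-(hydroxymethyl)but-2-enoate F8, and acetylation of F8 (Ac2O, pyridine) gives 29.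

Further compounds
F1 | step 11 | 1-[(2R,3S)-3-(tert-butyldimethylsilyloxy)-4-methoxy-6-oxo-2-(prop-1-en-2-yl)-2,3,3a,4,5,6-hexahydro-1-benzofuran-5-yl]ethanone | C=C(C)[C@H]1OC2=CC(=O)C(C(C)=O)C(OC)C2[C@@H]1O[Si](C)(C)C(C)(C)C
F2 | step 10 | methyl (2E)-2-[(4S,5R)-4-hydroxy-5-(prop-1-en-2-yl)oxolan-2-ylidene]acetate | COC(=O)/C=C1\C[C@H](O)[C@@H](C(C)=C)O1
F3 | step 10 | (4S,5R)-2-[(Z)-2-methoxy-2-(trimethylsilyloxy)ethenyl]-5-(prop-1-en-2-yl)-4-(trimethylsilyloxy)-4,5-dihydrofuran | C=C(C)[C@H]1OC(\C=C(\OC)O[Si](C)(C)C)=C[C@@H]1O[Si](C)(C)C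
F4 | step 10 | 1-[(2R,3S)-3,6-dihydroxy-2-(prop-1-en-2-yl)-2,3-dihydro-1-benzofuran-5-yl]ethanone | C=C(C)[C@H]1Oc2cc(O)c(C(C)=O)cc2[C@@H]1O
F5 | step 18 | tert-butyldimethylsilyl (Z)-2-[(tert-butyldimethylsilyloxy)methyl]but-2-enoate | C/C=C(/CO[Si](C)(C)C(C)(C)C)C(=O)O[Si](C)(C)C(C)(C)C
F6 | step 18 | (Z)-2-[(tert-butyldimethylsilyloxy)methyl]but-2-enoic acid | C/C=C(/CO[Si](C)(C)C(C)(C)C)C(=O)O
F7 | step 18 | (2R,3S)-5-acetyl-6-methoxy-2-(prop-1-en-2-yl)-2,3-dihydro-1-benzofuran-3-yl (Z)-2-[(tert-butyldimethylsilyloxy)methyl]but-2-enoate | C=C(C)[C@H]1Oc2cc(OC)c(C(C)=O)cc2[C@@H]1OC(=O)/C(=C\C)CO[Si](C)(C)C(C)(C)C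
F8 | step 18 | (2R,3S)-5-acetyl-6-methoxy-2-(prop-1-en-2-yl)-2,3-dihydro-1-benzofuran-3-yl (Z)-2-(hydroxymethyl)but-2-enoate | C=C(C)[C@H]1Oc2cc(OC)c(C(C)=O)cc2[C@@H]1OC(=O)/C(=C\C)CO
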